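**Retrosynthetic overview**

1. Target 17 comes from Heck arylation of the C1‑vinyl group of 16 with aryl iodide 3, and 16 from methylenation of aldehyde 15. The cyclohexene is numbered C1 (quaternary: CH3 and the arylvinyl arm), C2 (CH–aryl), C3H=C4(CH3), C5H2, C6H2.
2. 15 comes from the acyclic Z,Z allyl vinyl ether 13 in one flask: a [3,3] shift makes the C1–C2 σ bond with both stereocentres, then ring‑closing metathesis makes C3=C4. The cyclohexene is the only ring built (both coumarin rings come ready‑made from umbelliferone) and it is closed before the second coumarin is attached.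
3. Enabling feature: C1 carries a one‑carbon arm at the aldehyde level and C2 is allylic to C3=C4, so O=CH–C1–C2–C3=C4 is a 4‑pentenal (Claisen) array. C4 with its methyl sits at the end of the C1–C6–C5 chain, where an isopropenyl tether meets the alkene that the rearrangement leaves on C2.
4. 13 comes from Cu‑catalysed O‑vinylation of the (R,Z)‑allylic alcohol 6 (from 3 and (R)‑but‑3‑yn‑2‑ol, then Z‑selective semihydrogenation) with the (Z)‑vinyl iodide 12 (carbocupration of propyne).
5. The single chiral‑pool carbinol centre of 6 controls both ring stereocentres and then leaves as propene.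

Key step: step 7

Assumption: the key step is run in one flask in two stages (heat, then Ru catalyst) without isolating aldehyde 14; iodination of umbelliferone with I2/KI/NH3 is taken to go to C‑8, as is usual for this phenol.

**Step 1**
Reactants: 1 7‑hydroxy‑2H‑chromen‑2‑one (umbelliferone)
Product: 2 7‑hydroxy‑8‑iodo‑2H‑chromen‑2‑one
Conditions: I2, KI, 25% aq. NH3, 0 °C to rt; then dil. H2SO4
Reagents that add atoms: iodine, II
Why: Electrophilic aromatic iodination of the phenoxide should go to C‑8, the position between the two ring oxygens.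

**Step 2**
Reactants: 2 7‑hydroxy‑8‑iodo‑2H‑chromen‑2‑one
Product: 3 8‑iodo‑7‑methoxy‑2H‑chromen‑2‑one
Conditions: MeI, K2CO3, acetone, reflux
Reagents that add atoms: iodomethane, CI
Why: Williamson O‑methylation; carbonate in dry acetone leaves the lactone closed, and capping the phenol prevents later cyclisation onto the ortho alkyne.

**Step 3**
Reactants: 3 8‑iodo‑7‑methoxy‑2H‑chromen‑2‑one; 4 (R)‑but‑3‑yn‑2‑ol
Product: 5 8‑[(3R)‑3‑hydroxybut‑1‑yn‑1‑yl]‑7‑methoxy‑2H‑chromen‑2‑one
Conditions: PdCl2(PPh3)2 (3 mol %), CuI (5 mol %), Et3N, THF, 45 °C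
Reagents that add atoms: none
Why: Sonogashira coupling of the aryl iodide with the terminal alkyne; the chiral‑pool carbinol centre is not touched.

**Step 4**
Reactants: 5 8‑[(3R)‑3‑hydroxybut‑1‑yn‑1‑yl]‑7‑methoxy‑2H‑chromen‑2‑one
Product: 6 8‑[(1Z,3R)‑3‑hydroxybut‑1‑en‑1‑yl]‑7‑methoxy‑2H‑chromen‑2‑one
Conditions: H2 (1 atm), Lindlar catalyst, quinoline, EtOAc, rt
Reagents that add atoms: none
Why: Semihydrogenation over poisoned palladium delivers H2 syn to give the Z‑alkene and should stop before the alkene or the coumarin C3=C4 bond is reduced.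

**Step 5**
Reactants: 7 4‑bromo‑2‑methylbut‑1‑ene; 8 propyne
Product: 12 (1Z)‑1‑iodo‑2,5‑dimethylhexa‑1,5‑diene, via homoallyl Grignard reagent 9 (not isolated), via alkylcopper reagent 10 (not isolated), via alkenylcopper reagent 11 (not isolated)
Conditions: Mg, Et2O; CuBr·SMe2, Me2S/Et2O, −45 °C; propyne, −25 °C; then I2, THF, −60 to 0 °C
Reagents that add atoms: iodine, II
Why: Carbocupration of a terminal alkyne is a syn addition that places copper on the terminal carbon, and iodinolysis with retention gives the Z‑iodide (iodine cis to the chain).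

**Step 6**
Reactants: 6 8‑[(1Z,3R)‑3‑hydroxybut‑1‑en‑1‑yl]‑7‑methoxy‑2H‑chromen‑2‑one; 12 (1Z)‑1‑iodo‑2,5‑dimethylhexa‑1,5‑diene
Product: 13 8‑[(1Z,3R)‑3‑{[(1Z)‑2,5‑dimethylhexa‑1,5‑dien‑1‑yl]oxy}but‑1‑en‑1‑yl]‑7‑methoxy‑2H‑chromen‑2‑one
Conditions: CuI (10 mol %), 3,4,7,8‑tetramethyl‑1,10‑phenanthroline (20 mol %), Cs2CO3, toluene, 80 °C
Reagents that add atoms: none
Why: Copper‑catalysed Ullmann‑type O‑vinylation of an allylic alcohol with a vinyl iodide keeps the iodide geometry and the carbinol configuration (the C–O bond of the alcohol is not broken), and 80 °C is below the temperature of the rearrangement.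

**Step 7**
Reactants: 13 8‑[(1Z,3R)‑3‑{[(1Z)‑2,5‑dimethylhexa‑1,5‑dien‑1‑yl]oxy}but‑1‑en‑1‑yl]‑7‑methoxy‑2H‑chromen‑2‑one
Product: 15 (1S,2S)‑2‑(7‑methoxy‑2‑oxo‑2H‑chromen‑8‑yl)‑1,4‑dimethylcyclohex‑3‑ene‑1‑carbaldehyde, via Claisen aldehyde 14 (not isolated)
Conditions: mesitylene (0.01 M), 140 °C, sealed tube, base‑washed glass; then 70 °C, Grubbs II (5 mol %), 1,4‑benzoquinone (10 mol %)
Reagents that add atoms: none
Why: Heating sends the allyl vinyl ether through a chair [3,3] transition state (Claisen rearrangement; closest precedent is the thermal shift of allyl vinyl ethers made by copper‑catalysed O‑vinylation, which builds vicinal quaternary and tertiary centres), forming the C1–C2 σ bond and unveiling aldehyde 14, whose (E)‑propenyl and isopropenyl groups are then joined by Ru‑catalysed ring‑closing metathesis, which forms C3=C4 and expels propene. The six‑membered ring is closed by metathesis through a ruthenacyclobutane between C3 (propenyl carbon on C2) and C4 (isopropenyl carbon), the only closure open to the catalyst because the remaining alkenes are the electron‑poor coumarin C3=C4 bonds. Both stereocentres arise in the sigmatropic step: the Z enol ether (oxygen cis to the C6 chain) and the Z aryl alkene fix aryl cis to formyl in the chair, and the (R)‑carbinol carbon transfers its configuration to give (1S,2S)‑15, which has the spatial arrangement of the (1R,2R) target (the descriptors differ only through CIP priorities). The step needs the chair with the carbinol methyl equatorial, and this is secured by the Z aryl group, which sits axial on the bond‑forming terminus and would clash 1,3‑diaxially with an axial methyl, so the methyl‑axial chair that would lead to the enantiomeric ring is closed off. The formyl group sits on the quaternary carbon and cannot epimerise, and benzoquinone suppresses Ru–H migration of the new alkene into conjugation with the aryl ring.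

**Step 8**
Reactants: 15 (1S,2S)‑2‑(7‑methoxy‑2‑oxo‑2H‑chromen‑8‑yl)‑1,4‑dimethylcyclohex‑3‑ene‑1‑carbaldehyde
Product: 16 8‑[(1R,6R)‑6‑ethenyl‑3,6‑dimethylcyclohex‑2‑en‑1‑yl]‑7‑methoxy‑2H‑chromen‑2‑one
Conditions: Ph3PCH3Br, KOtBu, THF, 0 °C to rt
Reagents that add atoms: methyltriphenylphosphonium bromide, C[P+](c1ccccc1)(c1ccccc1)c1ccccc1.[Br-]
Why: Wittig methylenation of a non‑enolisable aldehyde on a quaternary carbon; no stereocentre can epimerise.

**Step 9**
Reactants: 16 8‑[(1R,6R)‑6‑ethenyl‑3,6‑dimethylcyclohex‑2‑en‑1‑yl]‑7‑methoxy‑2H‑chromen‑2‑one; 3 8‑iodo‑7‑methoxy‑2H‑chromen‑2‑one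
Product: 17 7‑methoxy‑8‑[(E)‑2‑[(1R,2R)‑2‑(7‑methoxy‑2‑oxo‑2H‑chromen‑8‑yl)‑1,4‑dimethylcyclohex‑3‑en‑1‑yl]ethenyl]‑2H‑chromen‑2‑one
Conditions: Pd2(dba)3 (2.5 mol %), [HP(t‑Bu)3]BF4 (10 mol %), Cy2NMe, 1,4‑dioxane, 80 °C
Reagents that add atoms: none
Why: Mizoroki–Heck arylation; the aryl group adds to the CH2 terminus and, with a quaternary carbon on the other side, syn β‑hydride elimination can only give the E‑arylvinyl group, while the trisubstituted ring alkene stays inert.

**Compound list**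

1 | 7‑hydroxy‑2H‑chromen‑2‑one (umbelliferone) | O=c1ccc2ccc(O)cc2o1 | starting material
2 | 7‑hydroxy‑8‑iodo‑2H‑chromen‑2‑one | O=c1ccc2ccc(O)c(I)c2o1 | intermediate
3 | 8‑iodo‑7‑methoxy‑2H‑chromen‑2‑one | COc1ccc2ccc(=O)oc2c1I | intermediate
4 | (R)‑but‑3‑yn‑2‑ol | C[C@@H](O)C#C | starting material
5 | 8‑[(3R)‑3‑hydroxybut‑1‑yn‑1‑yl]‑7‑methoxy‑2H‑chromen‑2‑one | C[C@@H](O)C#Cc1c(OC)ccc2ccc(=O)oc12 | intermediate
6 | 8‑[(1Z,3R)‑3‑hydroxybut‑1‑en‑1‑yl]‑7‑methoxy‑2H‑chromen‑2‑one | C[C@@H](O)/C=C\c1c(OC)ccc2ccc(=O)oc12 | intermediate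
7 | 4‑bromo‑2‑methylbut‑1‑ene | C=C(C)CCBr | starting material
8 | propyne | CC#C | starting material
9 | (3‑methylbut‑3‑en‑1‑yl)magnesium bromide | C=C(C)CC[Mg]Br | intermediate
10 | (3‑methylbut‑3‑en‑1‑yl)copper | C=C(C)CC[Cu] | intermediate
11 | [(1Z)‑2,5‑dimethylhexa‑1,5‑dien‑1‑yl]copper | C=C(C)CC/C(C)=C\[Cu] | intermediate
12 | (1Z)‑1‑iodo‑2,5‑dimethylhexa‑1,5‑diene | C=C(C)CC/C(C)=C\I | intermediate
13 | 8‑[(1Z,3R)‑3‑{[(1Z)‑2,5‑dimethylhexa‑1,5‑dien‑1‑yl]oxy}but‑1‑en‑1‑yl]‑7‑methoxy‑2H‑chromen‑2‑one | C=C(C)CC/C(C)=C\O[C@H](C)/C=C\c1c(OC)ccc2ccc(=O)oc12 | intermediate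
14 | (2S,3S,4E)‑3‑(7‑methoxy‑2‑oxo‑2H‑chromen‑8‑yl)‑2‑methyl‑2‑(3‑methylbut‑3‑en‑1‑yl)hex‑4‑enal | O=C[C@@](C)(CCC(C)=C)[C@@H](/C=C/C)c1c(OC)ccc2ccc(=O)oc12 | intermediate
15 | (1S,2S)‑2‑(7‑methoxy‑2‑oxo‑2H‑chromen‑8‑yl)‑1,4‑dimethylcyclohex‑3‑ene‑1‑carbaldehyde (aryl cis to formyl) | O=C[C@@]1(C)CCC(C)=C[C@H]1c1c(OC)ccc2ccc(=O)oc12 | intermediate
16 | 8‑[(1R,6R)‑6‑ethenyl‑3,6‑dimethylcyclohex‑2‑en‑1‑yl]‑7‑methoxy‑2H‑chromen‑2‑one | C=C[C@@]1(C)CCC(C)=C[C@H]1c1c(OC)ccc2ccc(=O)oc12 | intermediate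
17 | 7‑methoxy‑8‑[(E)‑2‑[(1R,2R)‑2‑(7‑methoxy‑2‑oxo‑2H‑chromen‑8‑yl)‑1,4‑dimethylcyclohex‑3‑en‑1‑yl]ethenyl]‑2H‑chromen‑2‑one | COc1ccc2ccc(=O)oc2c1/C=C/[C@@]1(C)CCC(C)=C[C@H]1c1c(OC)ccc2ccc(=O)oc12 | target

**Step count**

Total: 9 steps. Longest linear sequence: 8 steps (1, 2, 3, 4, 6, 7, 8, 9).

**Steps most likely to fail**

Step 7. Three processes may interfere. The allylic C–O bond may ionise (the carbinol carbon is allylic to an electron‑rich aryl alkene) and compete with the concerted shift. Aldehyde 14 may undergo a thermal carbonyl‑ene reaction with its isopropenyl group while it waits at 140 °C. The metathesis may stall at the hindered propenyl group, or the new alkene may migrate. The fallback sets out from aryl iodide 3 and comes back at 15, and it replaces the acyclic ether by a cyclic allyl vinyl ether whose ring enforces the transition‑state geometry. Purchased methacrolein dimer, 2,5‑dimethyl‑3,4‑dihydro‑2H‑pyran‑2‑carbaldehyde F1, would be converted with Cl2CHBpin, CrCl2 and LiI (Takai–Utimoto‑type boryl olefination) into the (E)‑alkenylboronate F2. Suzuki–Miyaura coupling of F2 with 3 would give the 2‑(arylvinyl)dihydropyran F3. Heating F3 (o‑dichlorobenzene, about 200 °C) should bring about the Claisen ring contraction through a boat, in which the E alkene places aryl cis to formyl, to give the racemic cis‑aldehyde F4. Aldehyde 15 would be taken from F4 by preparative chromatography on a chiral stationary phase.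

Step 6. The hindered secondary alkoxide may exchange slowly at copper, base at 80 °C may cause Z‑to‑E drift or elimination, and the enol ether may hydrolyse on isolation. The fallback sets out from vinyl iodide 12 and comes back at 13, and it replaces the Ullmann‑type coupling by an oxidative copper(II) coupling of a boron partner at room temperature (Chan–Lam type). Iodine–lithium exchange on 12 (t‑BuLi, −78 °C) and trapping with 2‑isopropoxy‑4,4,5,5‑tetramethyl‑1,3,2‑dioxaborolane would give the (Z)‑alkenylboronate F5. F5 would be coupled with alcohol 6 using Cu(OAc)2, Et3N and 4 Å sieves in CH2Cl2 under air to give 13 with retention of both alkene geometries.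

Step 9. Carbopalladation between a di‑ortho‑substituted arylpalladium species and an alkene next to a quaternary carbon may be slow, so that reduction of 3 or arylation of a coumarin C3=C4 bond takes over. The fallback sets out from aldehyde 15 (it replaces steps 8 and 9) and comes back at 17. Aldehyde 15 would be treated with Cl2CHBpin, CrCl2 and LiI in THF to give the (E)‑alkenylboronate F6. Suzuki–Miyaura coupling of F6 with 3 (Pd(OAc)2, SPhos, K3PO4, THF/H2O, 50 °C) would give 17, with the C–C bond formed by transmetalation instead of alkene insertion.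

**Further compounds**

F1 | step 7 | 2,5‑dimethyl‑3,4‑dihydro‑2H‑pyran‑2‑carbaldehyde (methacrolein dimer, racemic, purchased) | O=CC1(C)CCC(C)=CO1
F2 | step 7 | 2‑[(E)‑2‑(2,5‑dimethyl‑3,4‑dihydro‑2H‑pyran‑2‑yl)ethenyl]‑4,4,5,5‑tetramethyl‑1,3,2‑dioxaborolane (racemic) | CC1(C)OB(/C=C/C2(C)CCC(C)=CO2)OC1(C)C
F3 | step 7 | 8‑[(E)‑2‑(2,5‑dimethyl‑3,4‑dihydro‑2H‑pyran‑2‑yl)ethenyl]‑7‑methoxy‑2H‑chromen‑2‑one (racemic) | COc1ccc2ccc(=O)oc2c1/C=C/C1(C)CCC(C)=CO1
F4 | step 7 | racemic cis‑2‑(7‑methoxy‑2‑oxo‑2H‑chromen‑8‑yl)‑1,4‑dimethylcyclohex‑3‑ene‑1‑carbaldehyde (15 and its enantiomer, 1:1) | O=C[C@@]1(C)CCC(C)=C[C@H]1c1c(OC)ccc2ccc(=O)oc12.O=C[C@]1(C)CCC(C)=C[C@@H]1c1c(OC)ccc2ccc(=O)oc12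
F5 | step 6 | 2‑[(1Z)‑2,5‑dimethylhexa‑1,5‑dien‑1‑yl]‑4,4,5,5‑tetramethyl‑1,3,2‑dioxaborolane | C=C(C)CC/C(C)=C\B1OC(C)(C)C(C)(C)O1
F6 | step 9 | 8‑[(1R,6R)‑3,6‑dimethyl‑6‑[(E)‑2‑(4,4,5,5‑tetramethyl‑1,3,2‑dioxaborolan‑2‑yl)ethenyl]cyclohex‑2‑en‑1‑yl]‑7‑methoxy‑2H‑chromen‑2‑one | CC1(C)OB(/C=C/[C@@]2(C)CCC(C)=C[C@H]2c2c(OC)ccc3ccc(=O)oc23)OC1(C)C
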